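## Retrosynthetic overview

1. Miyabenol A ⇐ lipase-mediated global deacetylation of its nonaacetate ⇐ Heck coupling of 4-acetoxystyrene with the C4 bromide of ring A of an all-trans tris(dihydrobenzofuran).
2. Each dihydrobenzofuran (C2–C3 bond) ⇐ Rh(II)-catalysed enantioselective C–H insertion of a diaryl carbene into the OCH2 of an ortho 4-methoxybenzyl ether, then acid epimerisation of C2 (cis → trans).
3. Each carbene ⇐ hydrazone ⇐ diaryl ketone ⇐ aryl-lithium (from the C4 bromide of the growing chain) plus one achiral aldehyde **5**, used three times.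
4. Ring order: C (carrying the 3,5-dioxygenated aryl) → B → A; the stilbene is added last.
5. Aldehyde **5** ⇐ 1-bromo-3,5-dimethoxybenzene (formylation, ortho-demethylation, PMB ether).

Assumption 1: the target SMILES is read as ring A (2R,3R), ring B (2S,3S), ring C (2R,3R), all trans; ring A carries the styryl group and ring C the 3,5-dihydroxyphenyl.

Assumption 2: Rh2(R-PTAD)4 is taken to give the (3R) ring and Rh2(S-PTAD)4 the (3S) ring. This is by analogy and must be checked on compound **9** (X-ray with Br anomalous dispersion); if reversed, swap the two catalyst enantiomers.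

## Route

**Step 1**
Reactants: **1**, 1-bromo-3,5-dimethoxybenzene
Product: **2**, 2-bromo-4,6-dimethoxybenzaldehyde
Conditions: POCl3, DMF, 0 → 100 °C; aq. NaOAc
Reagents that add atoms: DMF, CN(C)C=O (formyl C); water, O (carbonyl O on iminium hydrolysis)
Why: Vilsmeier–Haack formylation goes para to one OMe and ortho to the other (as for resorcinol dimethyl ether), not between the two OMe groups.

**Step 2**
Reactants: **2**
Product: **3**, 2-bromo-6-hydroxy-4-methoxybenzaldehyde
Conditions: BCl3, CH2Cl2, −78 → 0 °C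
Reagents that add atoms: none
Why: Chelation-controlled demethylation cleaves only the OMe ortho to the aldehyde.

**Step 3**
Reactants: **3**; **4**, 4-methoxybenzyl chloride
Product: **5**, 2-bromo-4-methoxy-6-[(4-methoxybenzyl)oxy]benzaldehyde
Conditions: K2CO3, TBAI (cat.), DMF, 60 °C
Reagents that add atoms: **4**, COc1ccc(CCl)cc1
Why: Williamson etherification; the PMB group later supplies C2 and its 4-oxygenated aryl.

**Step 4**
Reactants: **1** (as 3,5-dimethoxyphenylmagnesium bromide); **5**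
Product: **6**, (±)-{2-bromo-4-methoxy-6-[(4-methoxybenzyl)oxy]phenyl}(3,5-dimethoxyphenyl)methanol
Conditions: **1**, Mg, THF; then **5**, THF, −78 → 0 °C
Reagents that add atoms: the Grignard from **1**, COc1cc([Mg]Br)cc(OC)c1
Why: Grignard 1,2-addition to the aldehyde is much faster than any Mg/Br exchange with the aryl bromide.

**Step 5**
Reactants: **6**
Product: **7**, {2-bromo-4-methoxy-6-[(4-methoxybenzyl)oxy]phenyl}(3,5-dimethoxyphenyl)methanone
Conditions: Dess–Martin periodinane, NaHCO3, CH2Cl2, rt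
Reagents that add atoms: none
Why: Dess–Martin oxidation of a benzhydrol; PMB ether and ArBr are inert.

**Step 6**
Reactants: **7**
Product: **8**, hydrazone of **7** (E/Z mixture)
Conditions: anhydrous N2H4 (20 equiv), AcOH (cat.), n-BuOH, 110 °C, sealed tube
Reagents that add atoms: hydrazine, NN
Why: Hydrazone condensation; forcing conditions are needed because the ketone is di-ortho-substituted.

**Step 7**
Reactants: **8**
Product: **9**, (2S,3R)-4-bromo-3-(3,5-dimethoxyphenyl)-6-methoxy-2-(4-methoxyphenyl)-2,3-dihydrobenzofuran (cis)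
Conditions: MnO2, CH2Cl2, 0 °C; filter; Rh2(R-PTAD)4 (1 mol %), CH2Cl2, −20 → 0 °C
Reagents that add atoms: none
Why: Oxidation gives the diaryldiazomethane; enantioselective Rh-carbene 1,5 C–H insertion into the benzylic OCH2 sets C3 (R) under catalyst control, with C2 formed cis. This is the first stereocentre.

**Step 8**
Reactants: **9**
Product: **10**, (2R,3R)-4-bromo-3-(3,5-dimethoxyphenyl)-6-methoxy-2-(4-methoxyphenyl)-2,3-dihydrobenzofuran (trans)
Conditions: TFA, CH2Cl2, 0 °C → rt
Reagents that add atoms: none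
Why: Reversible ionisation of the C2–O bond (p-methoxybenzylic cation) and re-closure gives the thermodynamic trans isomer; C3 is not touched.

**Step 9**
Reactants: **10**; **5**
Product: **11**, {2-bromo-4-methoxy-6-[(4-methoxybenzyl)oxy]phenyl}[(2R,3R)-3-(3,5-dimethoxyphenyl)-6-methoxy-2-(4-methoxyphenyl)-2,3-dihydrobenzofuran-4-yl]methanol (carbinol epimers)
Conditions: n-BuLi (1.05 equiv), THF, −78 °C, 15 min; then **5**, −78 → −20 °C
Reagents that add atoms: **5**, COc1ccc(COc2cc(OC)cc(Br)c2C=O)cc1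
Why: Br/Li exchange then 1,2-addition; at −78 °C both outrun deprotonation at C3–H, and the carbinol centre is removed in the next step.

**Step 10**
Reactants: **11**
Product: **12**, the corresponding diaryl ketone
Conditions: Dess–Martin periodinane, NaHCO3, CH2Cl2, rt
Reagents that add atoms: none
Why: Dess–Martin oxidation; no epimerisable centre is adjacent to the new carbonyl.

**Step 11**
Reactants: **12**
Product: **13**, hydrazone of **12**
Conditions: anhydrous N2H4 (40 equiv), N2H4·HCl (0.5 equiv), n-BuOH, 130 °C, sealed tube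
Reagents that add atoms: hydrazine, NN
Why: Hydrazone condensation on a tri-ortho-substituted ketone, pushed by excess hydrazine and mild acid; the trans ring and ethers tolerate these conditions.

**Step 12**
Reactants: **13**
Product: **14**, 4-bromo-6-methoxy-2-(4-methoxyphenyl)-2,3-dihydrobenzofuran (ring B, 2R,3S, cis) bearing at C3 the C4-linked ring C unit of **10** (2R,3R)
Conditions: MnO2, CH2Cl2, 0 °C; filter; Rh2(S-PTAD)4 (1–2 mol %), CH2Cl2, −20 → 0 °C
Reagents that add atoms: none
Why: The same Rh-carbene 1,5 C–H insertion; the enantiomeric catalyst sets C3 of ring B as S, the opposite sense to ring C as the target requires, and ring C is not involved.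

**Step 13**
Reactants: **14**
Product: **15**, ring B (2S,3S)-trans, ring C (2R,3R)-trans bis(dihydrobenzofuran) bromide
Conditions: TFA, CH2Cl2, 0 °C → rt (stop at full conversion)
Reagents that add atoms: none
Why: C2 epimerisation as in step 8; five-membered re-closure by the phenolic oxygen should be much faster than Friedel–Crafts capture of the cation.

**Step 14**
Reactants: **15**; **5**
Product: **16**, carbinol from addition of the ring B C4 aryl-lithium to **5** (carbinol epimers)
Conditions: n-BuLi (1.05 equiv), THF, −78 °C; then **5**, −78 → −20 °C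
Reagents that add atoms: **5**, COc1ccc(COc2cc(OC)cc(Br)c2C=O)cc1
Why: Br/Li exchange and 1,2-addition, as in step 9.

**Step 15**
Reactants: **16**
Product: **17**, the corresponding diaryl ketone
Conditions: Dess–Martin periodinane, NaHCO3, CH2Cl2, rt
Reagents that add atoms: none
Why: Dess–Martin oxidation, as in step 10.

**Step 16**
Reactants: **17**
Product: **18**, hydrazone of **17**
Conditions: anhydrous N2H4 (40 equiv), N2H4·HCl (0.5 equiv), n-BuOH, 130 °C, sealed tube
Reagents that add atoms: hydrazine, NN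
Why: Hydrazone condensation, as in step 11.

**Step 17**
Reactants: **18**
Product: **19**, tris(dihydrobenzofuran) bromide with ring A (2S,3R)-cis, ring B (2S,3S), ring C (2R,3R)
Conditions: MnO2, CH2Cl2, 0 °C; filter; Rh2(R-PTAD)4 (1–2 mol %), CH2Cl2, −20 → 0 °C
Reagents that add atoms: none
Why: Third Rh-carbene 1,5 C–H insertion; Rh2(R-PTAD)4 sets C3 of ring A as R.

**Step 18**
Reactants: **19**
Product: **20**, all-trans octamethyl bromide: ring A (2R,3R), ring B (2S,3S), ring C (2R,3R)
Conditions: TFA, CH2Cl2, 0 °C → rt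
Reagents that add atoms: none
Why: C2 epimerisation of ring A to trans, as in step 8; the other rings are already at equilibrium.

**Step 19**
Reactants: **20**
Product: **21**, octaphenol bromide (all eight OMe → OH)
Conditions: BBr3 (30 equiv), CH2Cl2, −78 °C → rt; MeOH/H2O quench
Reagents that add atoms: none
Why: Lewis-acid ether cleavage, done before the acid-sensitive stilbene exists; any opened dihydrofuran re-closes to trans on work-up.

**Step 20**
Reactants: **21**
Product: **22**, octaacetate bromide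
Conditions: Ac2O, pyridine, DMAP (cat.), rt
Reagents that add atoms: acetic anhydride, CC(=O)OC(C)=O
Why: Peracetylation protects the air-sensitive polyphenol for Pd chemistry and chromatography.

**Step 21**
Reactants: **22**; **23**, 4-acetoxystyrene
Product: **24**, miyabenol A nonaacetate (E-alkene)
Conditions: Pd2(dba)3 (2.5 mol %), P(t-Bu)3·HBF4 (10 mol %), Cy2NMe, 1,4-dioxane, 80 °C, dark
Reagents that add atoms: **23**, CC(=O)Oc1ccc(C=C)cc1
Why: Mizoroki–Heck coupling of a mono-ortho-substituted aryl bromide gives the E-stilbene; no stereocentre is involved and aryl acetates survive the hindered amine base.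

**Step 22**
Reactants: **24**
Product: **25**, miyabenol A
Conditions: lipase (Candida antarctica lipase B, immobilised), n-BuOH (excess), MTBE/THF, 40 °C, Ar, dark
Reagents that add atoms: none
Why: Lipase-catalysed transesterification removes all nine unhindered aryl acetates at neutral pH. This avoids acid (stilbene/dihydrofuran Friedel–Crafts rearrangement) and phenoxide oxidation.

## Compound list

1 | 1-bromo-3,5-dimethoxybenzene | COc1cc(Br)cc(OC)c1 | starting material
2 | 2-bromo-4,6-dimethoxybenzaldehyde | COc1cc(OC)c(C=O)c(Br)c1 | intermediate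
3 | 2-bromo-6-hydroxy-4-methoxybenzaldehyde | COc1cc(O)c(C=O)c(Br)c1 | intermediate
4 | 4-methoxybenzyl chloride | COc1ccc(CCl)cc1 | starting material
5 | 2-bromo-4-methoxy-6-[(4-methoxybenzyl)oxy]benzaldehyde | COc1ccc(COc2cc(OC)cc(Br)c2C=O)cc1 | intermediate
6 | (±)-ring C diaryl carbinol | COc1ccc(COc2cc(OC)cc(Br)c2C(O)c2cc(OC)cc(OC)c2)cc1 | intermediate
7 | ring C diaryl ketone | COc1ccc(COc2cc(OC)cc(Br)c2C(=O)c2cc(OC)cc(OC)c2)cc1 | intermediate
8 | hydrazone of 7 | COc1ccc(COc2cc(OC)cc(Br)c2C(=NN)c2cc(OC)cc(OC)c2)cc1 | intermediate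
9 | (2S,3R)-cis ring C bromide | Brc1cc(OC)cc2c1[C@@H](c1cc(OC)cc(OC)c1)[C@@H](c1ccc(OC)cc1)O2 | intermediate
10 | (2R,3R)-trans ring C bromide | Brc1cc(OC)cc2c1[C@@H](c1cc(OC)cc(OC)c1)[C@H](c1ccc(OC)cc1)O2 | intermediate
11 | ring B carbinol on ring C | OC(c1c(Br)cc(OC)cc1OCc1ccc(OC)cc1)c1cc(OC)cc2c1[C@@H](c1cc(OC)cc(OC)c1)[C@H](c1ccc(OC)cc1)O2 | intermediate
12 | ring B ketone on ring C | O=C(c1c(Br)cc(OC)cc1OCc1ccc(OC)cc1)c1cc(OC)cc2c1[C@@H](c1cc(OC)cc(OC)c1)[C@H](c1ccc(OC)cc1)O2 | intermediate
13 | hydrazone of 12 | NN=C(c1c(Br)cc(OC)cc1OCc1ccc(OC)cc1)c1cc(OC)cc2c1[C@@H](c1cc(OC)cc(OC)c1)[C@H](c1ccc(OC)cc1)O2 | intermediate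
14 | B (2R,3S)-cis / C (2R,3R) bromide | Brc1cc(OC)cc2c1[C@H](c1cc(OC)cc3c1[C@@H](c1cc(OC)cc(OC)c1)[C@H](c1ccc(OC)cc1)O3)[C@H](c1ccc(OC)cc1)O2 | intermediate
15 | B (2S,3S)-trans / C (2R,3R) bromide | Brc1cc(OC)cc2c1[C@H](c1cc(OC)cc3c1[C@@H](c1cc(OC)cc(OC)c1)[C@H](c1ccc(OC)cc1)O3)[C@@H](c1ccc(OC)cc1)O2 | intermediate
16 | ring A carbinol on B–C | OC(c1c(Br)cc(OC)cc1OCc1ccc(OC)cc1)c1cc(OC)cc2c1[C@H](c1cc(OC)cc3c1[C@@H](c1cc(OC)cc(OC)c1)[C@H](c1ccc(OC)cc1)O3)[C@@H](c1ccc(OC)cc1)O2 | intermediate
17 | ring A ketone on B–C | O=C(c1c(Br)cc(OC)cc1OCc1ccc(OC)cc1)c1cc(OC)cc2c1[C@H](c1cc(OC)cc3c1[C@@H](c1cc(OC)cc(OC)c1)[C@H](c1ccc(OC)cc1)O3)[C@@H](c1ccc(OC)cc1)O2 | intermediate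
18 | hydrazone of 17 | NN=C(c1c(Br)cc(OC)cc1OCc1ccc(OC)cc1)c1cc(OC)cc2c1[C@H](c1cc(OC)cc3c1[C@@H](c1cc(OC)cc(OC)c1)[C@H](c1ccc(OC)cc1)O3)[C@@H](c1ccc(OC)cc1)O2 | intermediate
19 | A (2S,3R)-cis / B (2S,3S) / C (2R,3R) bromide | Brc1cc(OC)cc2c1[C@@H](c1cc(OC)cc3c1[C@H](c1cc(OC)cc4c1[C@@H](c1cc(OC)cc(OC)c1)[C@H](c1ccc(OC)cc1)O4)[C@@H](c1ccc(OC)cc1)O3)[C@@H](c1ccc(OC)cc1)O2 | intermediate
20 | all-trans octamethyl bromide, A (2R,3R) / B (2S,3S) / C (2R,3R) | Brc1cc(OC)cc2c1[C@@H](c1cc(OC)cc3c1[C@H](c1cc(OC)cc4c1[C@@H](c1cc(OC)cc(OC)c1)[C@H](c1ccc(OC)cc1)O4)[C@@H](c1ccc(OC)cc1)O3)[C@H](c1ccc(OC)cc1)O2 | intermediate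
21 | octaphenol bromide | Brc1cc(O)cc2c1[C@@H](c1cc(O)cc3c1[C@H](c1cc(O)cc4c1[C@@H](c1cc(O)cc(O)c1)[C@H](c1ccc(O)cc1)O4)[C@@H](c1ccc(O)cc1)O3)[C@H](c1ccc(O)cc1)O2 | intermediate
22 | octaacetate bromide | Brc1cc(OC(C)=O)cc2c1[C@@H](c1cc(OC(C)=O)cc3c1[C@H](c1cc(OC(C)=O)cc4c1[C@@H](c1cc(OC(C)=O)cc(OC(C)=O)c1)[C@H](c1ccc(OC(C)=O)cc1)O4)[C@@H](c1ccc(OC(C)=O)cc1)O3)[C@H](c1ccc(OC(C)=O)cc1)O2 | intermediate
23 | 4-acetoxystyrene | CC(=O)Oc1ccc(C=C)cc1 | starting material
24 | miyabenol A nonaacetate | CC(=O)Oc1ccc(/C=C/c2cc(OC(C)=O)cc3c2[C@@H](c2cc(OC(C)=O)cc4c2[C@H](c2cc(OC(C)=O)cc5c2[C@@H](c2cc(OC(C)=O)cc(OC(C)=O)c2)[C@H](c2ccc(OC(C)=O)cc2)O5)[C@@H](c2ccc(OC(C)=O)cc2)O4)[C@H](c2ccc(OC(C)=O)cc2)O3)cc1 | intermediate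
25 | miyabenol A | Oc1ccc(/C=C/c2cc(O)cc3c2[C@@H](c2cc(O)cc4c2[C@H](c2cc(O)cc5c2[C@@H](c2cc(O)cc(O)c2)[C@H](c2ccc(O)cc2)O5)[C@@H](c2ccc(O)cc2)O4)[C@H](c2ccc(O)cc2)O3)cc1 | target

## Totals and risks

Total steps: 22. Longest linear sequence: 22 steps from **1** (aldehyde **5** is made once and used three times).

Steps most likely to fail:

1. **Steps 11 and 16 (hydrazones of tri-ortho-substituted, electron-rich diaryl ketones).** Condensation may stall, or the ortho bromide may cyclise to an indazole at 130 °C. Fallback: avoid carbonyl condensation. Convert carbinol **11**/**16** to the benzhydryl azide (DPPA, DBU), expel N2 with base to the N–H ketimine, and trans-iminate with hydrazinium acetate.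

2. **Steps 12 and 17 (C–H insertion on hindered substrates that already carry stereocentres).** Catalyst/substrate mismatch, low dr at C3 or azine formation are possible. Fallback: change the ring-forming reaction. Remove the PMB group from carbinol **11**/**16** (DDQ), generate the o-quinone methide, and close the ring by trans-selective (4+1) annulation with a (4-methoxybenzyl)sulfonium ylide, using a chiral sulfide for facial control.

3. **Step 19 (BBr3 on the tris(dihydrobenzofuran)).** Ring-opened C2 cations could be trapped by a neighbouring resorcinol ring (seven-membered Friedel–Crafts), or demethylation may be incomplete. Fallback: change the protecting-group plan. Build the series with TIPS ethers, using a 4-(TIPS-oxy)benzyl ether as the insertion partner, and unmask with fluoride to reach **21** without Lewis acid.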